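Retrosynthesis: cut (a) the O8–acyl bond of the orsellinate, (b) the C6–C7 bond of the α-ketol, opening the carbocycle to a C6 aldehyde and a C7 methyl ketone, (c) O2–C3 and C4–C4a of the pyran ring (hydroxy alkynoate plus (E)-pent-3-en-1-yne), (d) C8–C8a (aldol).
Enabling feature: C6(=O)–C7(OH)(CH3) is an acyloin, and C6 is the carbonyl end of the vinylogous ester O2–C3=C4–C4a=C5–C6=O. C6 can therefore be an aldehyde held cis to C8a by the exocyclic C4a=C5 bond of a preformed pyran ring, six atoms from an acetyl group on C8.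
Forward: Evans syn-aldol (C8–C8a), alkynoate, Pd-catalysed alkyne addition with 6-endo-dig closure (pyran ring with E-ylidene ester), redox adjustment, carbene-catalysed crossed benzoin (carbocycle), acylation of O8, desilylation.
Stereochemistry: C8a and C8 from the (S)-benzyloxazolidinone auxiliary; C7 by substrate control from C8/C8a in the ring closure; both E-alkenes from (E)-pent-3-en-1-yne and the syn C–H addition.

Key step: step 13

Remark: intermediates carry the locants of the isochromenone target (C1, O2, C3 to C8a); acid 2 and enyne 17 are treated as purchasable, and 16 is drawn as the open hydroxy ketone although it may equilibrate with a cyclic hemiketal.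

Step 1
Reactants: 1 (4S)-4-benzyl-1,3-oxazolidin-2-one; 2 3-[(4-methoxybenzyl)oxy]propanoic acid
Product: 4 (4S)-4-benzyl-3-{3-[(4-methoxybenzyl)oxy]propanoyl}-1,3-oxazolidin-2-one, via mixed anhydride 3 (not isolated)
Conditions: t-BuCOCl, Et3N, THF, −20 °C; then 1, LiCl, −20 °C → rt
Reagents that add atoms: none
Why: Mixed-anhydride N-acylation of the oxazolidinone (pivaloyl activation, LiCl/Et3N) should give the imide without touching the PMB ether; no stereocentre is formed.

Step 2
Reactants: 4 imide; 5 methacrolein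
Product: 7 (4S)-4-benzyl-3-[(2S,3S)-3-hydroxy-2-{[(4-methoxybenzyl)oxy]methyl}-4-methylpent-4-enoyl]-1,3-oxazolidin-2-one, via boron enolate 6 (not isolated)
Conditions: Bu2BOTf, i-Pr2NEt, CH2Cl2, −78 → 0 °C; 5, −78 → 0 °C; then aq. NaH2PO4/Na2HPO4 (pH 7), MeOH, H2O2, 0 °C
Reagents that add atoms: none
Why: Evans syn-aldol reaction, in which the Z-boron enolate should add to methacrolein through a closed chair transition state on the face opposite the benzyl group of the (S)-auxiliary, setting C8a and C8 with the syn relationship and absolute configuration of the target.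

Step 3
Reactants: 7 aldol adduct
Product: 8 (4S)-4-benzyl-3-[(2S,3S)-3-[(tert-butyldimethylsilyl)oxy]-2-{[(4-methoxybenzyl)oxy]methyl}-4-methylpent-4-enoyl]-1,3-oxazolidin-2-one
Conditions: TBSOTf, 2,6-lutidine, CH2Cl2, 0 °C
Reagents that add atoms: tert-butyldimethylsilyl trifluoromethanesulfonate, CC(C)(C)[Si](C)(C)OS(=O)(=O)C(F)(F)F
Why: Silyl ether formation with the silyl triflate masks O8 as a robust group and poor leaving group for the later basic, reductive and oxidative steps.

Step 4
Reactants: 8 silyl ether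
Product: 9 (2S,3S)-3-[(tert-butyldimethylsilyl)oxy]-2-{[(4-methoxybenzyl)oxy]methyl}-4-methylpent-4-en-1-ol
Conditions: LiBH4, H2O (1 equiv), Et2O, 0 °C
Reagents that add atoms: none
Why: Reductive cleavage of the N-acyl oxazolidinone by LiBH4 should release the primary alcohol at the future C4a and return the auxiliary, silyl and PMB ethers being inert to borohydride.

Step 5
Reactants: 9 primary alcohol
Product: 10 (2S,3S)-3-[(tert-butyldimethylsilyl)oxy]-2-{[(4-methoxybenzyl)oxy]methyl}-4-methylpent-4-enal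
Conditions: Dess–Martin periodinane, pyridine, CH2Cl2, 0 °C → rt
Reagents that add atoms: none
Why: Dess–Martin oxidation under pyridine buffering should give the α-branched aldehyde without epimerising C8a or eliminating a β-oxygen substituent.

Step 6
Reactants: 10 aldehyde
Product: 11 (3S,4S)-1,1-dibromo-4-[(tert-butyldimethylsilyl)oxy]-3-{[(4-methoxybenzyl)oxy]methyl}-5-methylhexa-1,5-diene
Conditions: CBr4, PPh3, CH2Cl2, 0 °C
Reagents that add atoms: carbon tetrabromide, BrC(Br)(Br)Br
Why: Corey–Fuchs dibromo-olefination (Wittig-type reaction of the ylide formed in the flask) is a non-basic homologation that should leave the α-stereocentre intact.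

Step 7
Reactants: 11 dibromoalkene
Product: 13 methyl (4S,5S)-5-[(tert-butyldimethylsilyl)oxy]-4-{[(4-methoxybenzyl)oxy]methyl}-6-methylhept-6-en-2-ynoate, via lithium acetylide 12 (not isolated)
Conditions: n-BuLi (2.1 equiv), THF, −78 °C; then ClCO2Me, −78 → 0 °C
Reagents that add atoms: methyl chloroformate, COC(=O)Cl
Why: Second stage of the Corey–Fuchs sequence, in which bromine–lithium exchange and 1,2-shift should give the lithium acetylide, which is C-acylated by the chloroformate to the alkynoate that supplies C4a, C5 and C6.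

Step 8
Reactants: 13 alkynoate
Product: 15 methyl (4S,5S)-5-[(tert-butyldimethylsilyl)oxy]-4-{[(4-methoxybenzyl)oxy]methyl}-6-oxohept-2-ynoate, via ozonide 14 (not isolated)
Conditions: O3, CH2Cl2, −78 °C (Sudan Red 7B end point); then PPh3, −78 °C → rt
Reagents that add atoms: ozone, [O-][O+]=O
Why: Ozonolysis (Criegee mechanism) should cleave only the electron-rich 1,1-disubstituted alkene, since the electron-poor alkynoate reacts far more slowly and the dye end point protects the PMB ether, unveiling the C7 methyl ketone.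

Step 9
Reactants: 15 keto alkynoate
Product: 16 methyl (4S,5S)-5-[(tert-butyldimethylsilyl)oxy]-4-(hydroxymethyl)-6-oxohept-2-ynoate
Conditions: DDQ, CH2Cl2–aq. NaH2PO4/Na2HPO4 (pH 7), 0 °C → rt
Reagents that add atoms: none
Why: Oxidative PMB cleavage by DDQ (hydride abstraction, then hydrolysis of the oxocarbenium ion) should free the C1 hydroxyl under neutral conditions that spare the silyl ether and the base-sensitive alkynoate.

Step 10
Reactants: 16 hydroxy alkynoate; 17 (E)-pent-3-en-1-yne
Product: 19 methyl (2E)-2-{(3S)-3-[(1S)-1-[(tert-butyldimethylsilyl)oxy]-2-oxopropyl]-6-[(1E)-prop-1-en-1-yl]-2,3-dihydro-4H-pyran-4-ylidene}acetate, via dienyne 18 (not isolated)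
Conditions: Pd(OAc)2 (5 mol %), tris(2,6-dimethoxyphenyl)phosphine (5 mol %), toluene, rt; then AuCl(PPh3) (5 mol %), AgSbF6 (5 mol %), NaHCO3, CH2Cl2–MeCN, 0 °C → rt
Reagents that add atoms: none
Why: Palladium-catalysed syn addition of the terminal alkyne C–H bond across the alkynoate (alkyne–alkyne cross-coupling) should put the new alkynyl group on C4a trans to the ester, so the ester lies cis to C8a, and monovalent-gold-catalysed 6-endo-dig hydroalkoxylation by the C1 hydroxyl at C3 (the electrophilic δ-carbon of the ynenoate) then closes the pyran ring without creating a stereocentre.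

Step 11
Reactants: 19 pyranylidene ester
Product: 20 (2E)-2-{(3S)-3-[(1S,2RS)-1-[(tert-butyldimethylsilyl)oxy]-2-hydroxypropyl]-6-[(1E)-prop-1-en-1-yl]-2,3-dihydro-4H-pyran-4-ylidene}ethan-1-ol
Conditions: i-Bu2AlH (4 equiv), CH2Cl2, −78 °C; aq. potassium sodium tartrate work-up
Reagents that add atoms: none
Why: Exhaustive hydride reduction should take the conjugated ester to the allylic alcohol (C6) and the C7 ketone to a mixture of carbinol epimers, which is harmless because C7 is reoxidised in the next step.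

Step 12
Reactants: 20 diol
Product: 21 (2E)-2-{(3S)-3-[(1S)-1-[(tert-butyldimethylsilyl)oxy]-2-oxopropyl]-6-[(1E)-prop-1-en-1-yl]-2,3-dihydro-4H-pyran-4-ylidene}acetaldehyde
Conditions: Dess–Martin periodinane (3 equiv), pyridine, CH2Cl2, 0 °C → rt
Reagents that add atoms: none
Why: Double Dess–Martin oxidation should restore the C7 ketone and convert the allylic alcohol into the push–pull dienal in one operation, the pyridine buffer protecting the acid-labile dienyl carbinol.

Step 13
Reactants: 21 keto aldehyde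
Product: 22 (7R,8S,8aS)-8-[(tert-butyldimethylsilyl)oxy]-7-hydroxy-7-methyl-3-[(1E)-prop-1-en-1-yl]-1,7,8,8a-tetrahydro-6H-isochromen-6-one
Conditions: 2-(pentafluorophenyl)-6,7-dihydro-5H-pyrrolo[2,1-c][1,2,4]triazol-2-ium tetrafluoroborate (20 mol %), i-Pr2NEt (20 mol %), toluene, 25–40 °C
Reagents that add atoms: none
Why: The carbene generated from the triazolium salt adds to the C6 aldehyde and, after proton transfer, gives the acyl-anion equivalent (Breslow intermediate, here a dienaminol) whose C6 attacks the C7 ketone, and proton transfer with loss of the carbene delivers the α-ketol; this is an N-heterocyclic-carbene-catalysed intramolecular crossed aldehyde–ketone benzoin reaction, the closest precedent being closure of keto aldehydes to six-membered tertiary α-ketols. The carbocycle (C4a–C5–C6–C7–C8–C8a) closes in the 6-exo-trig mode. The new C7 stereocentre is controlled by C8 and C8a: in the half-chair transition state the C8 silyloxy group should sit pseudo-equatorial and anti to the forming C6–C7 bond (polar Felkin–Anh arrangement, H8 and H8a trans-diaxial), the bulky azolium unit on C6 should point away from C8, and the enol O–H···O=C7 hydrogen bond then places the ketone oxygen pseudo-equatorial and the methyl group axial, which corresponds to 7R with the C7 hydroxyl trans to O8. The step needs acyl-anion reactivity at C6 in preference to homoenolate or vinylogous reactivity and to intermolecular benzoin; the fully substituted β-carbon C4a, the electron-poor N-pentafluorophenyl carbene with a weak amine base, and the E-configured exocyclic C4a=C5 bond that holds C6 cis to C8a within reach of the ketone should secure this. The silyl ether on O8 is a poor leaving group, which should suppress vinylogous elimination across C8–C8a under the basic conditions.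

Step 14
Reactants: 22 silyl-protected ketol
Product: 23 (7R,8S,8aS)-7,8-dihydroxy-7-methyl-3-[(1E)-prop-1-en-1-yl]-1,7,8,8a-tetrahydro-6H-isochromen-6-one
Conditions: HF·pyridine, pyridine, THF, 0 °C → rt
Reagents that add atoms: none
Why: Fluoride-mediated cleavage of the secondary silyl ether under buffered, mildly acidic conditions should free O8 without the α-ketol rearrangement or retro-benzoin that basic fluoride sources could trigger.

Step 15
Reactants: 24 orsellinic acid (2,4-dihydroxy-6-methylbenzoic acid)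
Product: 25 tert-butyldimethylsilyl 2,4-bis[(tert-butyldimethylsilyl)oxy]-6-methylbenzoate
Conditions: TBSCl (3.3 equiv), imidazole, DMF, rt
Reagents that add atoms: tert-butyldimethylsilyl chloride, CC(C)(C)[Si](C)(C)Cl
Why: Exhaustive silylation of both phenols and the carboxylic acid (imidazole-promoted silyl transfer) gives a fully masked orsellinate in one step.

Step 16
Reactants: 25 tris-silyl orsellinate
Product: 26 2,4-bis[(tert-butyldimethylsilyl)oxy]-6-methylbenzoyl chloride
Conditions: (COCl)2, DMF (cat.), CH2Cl2, 0 °C → rt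
Reagents that add atoms: oxalyl chloride, O=C(Cl)C(=O)Cl
Why: Silyl esters are converted directly into acid chlorides by oxalyl chloride with catalytic DMF (Vilsmeier-type activation) under neutral conditions that leave aryl silyl ethers untouched.

Step 17
Reactants: 23 diol; 26 acid chloride
Product: 27 (7R,8S,8aS)-7-hydroxy-7-methyl-6-oxo-3-[(1E)-prop-1-en-1-yl]-1,7,8,8a-tetrahydro-6H-isochromen-8-yl 2,4-bis[(tert-butyldimethylsilyl)oxy]-6-methylbenzoate
Conditions: Et3N, DMAP (cat.), CH2Cl2, 0 °C → rt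
Reagents that add atoms: none
Why: DMAP-catalysed acylation (nucleophilic catalysis through the N-acylpyridinium ion) should occur at the secondary C8 hydroxyl in preference to the tertiary C7 hydroxyl for steric reasons, with retention at C8.

Step 18
Reactants: 27 bis-silyl ester
Product: 28 (7R,8S,8aS)-7-hydroxy-7-methyl-6-oxo-3-[(1E)-prop-1-en-1-yl]-1,7,8,8a-tetrahydro-6H-isochromen-8-yl 2,4-dihydroxy-6-methylbenzoate (target)
Conditions: Bu4NF, AcOH (1:1), THF, 0 °C
Reagents that add atoms: none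
Why: Buffered fluoride should cleave the two aryl silyl ethers rapidly at 0 °C, while acetic acid keeps the medium non-basic so that the C8 benzoate is not eliminated across C8–C8a.

Compound list
1 | (4S)-4-benzyl-1,3-oxazolidin-2-one | O=C1N[C@@H](Cc2ccccc2)CO1 | starting material
2 | 3-[(4-methoxybenzyl)oxy]propanoic acid | COc1ccc(COCCC(=O)O)cc1 | starting material
3 | 3-[(4-methoxybenzyl)oxy]propanoic pivalic anhydride (not isolated) | COc1ccc(COCCC(=O)OC(=O)C(C)(C)C)cc1 | intermediate
4 | (4S)-4-benzyl-3-{3-[(4-methoxybenzyl)oxy]propanoyl}-1,3-oxazolidin-2-one | O=C(CCOCc1ccc(OC)cc1)N1[C@@H](Cc2ccccc2)COC1=O | intermediate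
5 | methacrolein (2-methylprop-2-enal) | CC(=C)C=O | starting material
6 | Z-dibutylboron enolate of 4 (not isolated) | CCCCB(CCCC)O/C(=C\COCc1ccc(OC)cc1)N1[C@@H](Cc2ccccc2)COC1=O | intermediate
7 | (4S)-4-benzyl-3-[(2S,3S)-3-hydroxy-2-{[(4-methoxybenzyl)oxy]methyl}-4-methylpent-4-enoyl]-1,3-oxazolidin-2-one | O=C([C@@H](COCc1ccc(OC)cc1)[C@H](O)C(C)=C)N1[C@@H](Cc2ccccc2)COC1=O | intermediate
8 | (4S)-4-benzyl-3-[(2S,3S)-3-[(tert-butyldimethylsilyl)oxy]-2-{[(4-methoxybenzyl)oxy]methyl}-4-methylpent-4-enoyl]-1,3-oxazolidin-2-one | O=C([C@@H](COCc1ccc(OC)cc1)[C@H](O[Si](C)(C)C(C)(C)C)C(C)=C)N1[C@@H](Cc2ccccc2)COC1=O | intermediate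
9 | (2S,3S)-3-[(tert-butyldimethylsilyl)oxy]-2-{[(4-methoxybenzyl)oxy]methyl}-4-methylpent-4-en-1-ol | OC[C@@H](COCc1ccc(OC)cc1)[C@H](O[Si](C)(C)C(C)(C)C)C(C)=C | intermediate
10 | (2S,3S)-3-[(tert-butyldimethylsilyl)oxy]-2-{[(4-methoxybenzyl)oxy]methyl}-4-methylpent-4-enal | O=C[C@@H](COCc1ccc(OC)cc1)[C@H](O[Si](C)(C)C(C)(C)C)C(C)=C | intermediate
11 | (3S,4S)-1,1-dibromo-4-[(tert-butyldimethylsilyl)oxy]-3-{[(4-methoxybenzyl)oxy]methyl}-5-methylhexa-1,5-diene | BrC(Br)=C[C@@H](COCc1ccc(OC)cc1)[C@H](O[Si](C)(C)C(C)(C)C)C(C)=C | intermediate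
12 | lithium acetylide from 11 (not isolated) | [Li]C#C[C@@H](COCc1ccc(OC)cc1)[C@H](O[Si](C)(C)C(C)(C)C)C(C)=C | intermediate
13 | methyl (4S,5S)-5-[(tert-butyldimethylsilyl)oxy]-4-{[(4-methoxybenzyl)oxy]methyl}-6-methylhept-6-en-2-ynoate | COC(=O)C#C[C@@H](COCc1ccc(OC)cc1)[C@H](O[Si](C)(C)C(C)(C)C)C(C)=C | intermediate
14 | 1,2,4-trioxolane (ozonide) of 13 (not isolated) | COC(=O)C#C[C@@H](COCc1ccc(OC)cc1)[C@H](O[Si](C)(C)C(C)(C)C)C1(C)OCOO1 | intermediate
15 | methyl (4S,5S)-5-[(tert-butyldimethylsilyl)oxy]-4-{[(4-methoxybenzyl)oxy]methyl}-6-oxohept-2-ynoate | COC(=O)C#C[C@@H](COCc1ccc(OC)cc1)[C@H](O[Si](C)(C)C(C)(C)C)C(C)=O | intermediate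
16 | methyl (4S,5S)-5-[(tert-butyldimethylsilyl)oxy]-4-(hydroxymethyl)-6-oxohept-2-ynoate | COC(=O)C#C[C@@H](CO)[C@H](O[Si](C)(C)C(C)(C)C)C(C)=O | intermediate
17 | (E)-pent-3-en-1-yne | C/C=C/C#C | starting material
18 | methyl (2E,6E)-3-[(2S,3S)-3-[(tert-butyldimethylsilyl)oxy]-1-hydroxy-4-oxopentan-2-yl]octa-2,6-dien-4-ynoate (not isolated) | COC(=O)/C=C(/C#C/C=C/C)[C@@H](CO)[C@H](O[Si](C)(C)C(C)(C)C)C(C)=O | intermediate
19 | methyl (2E)-2-{(3S)-3-[(1S)-1-[(tert-butyldimethylsilyl)oxy]-2-oxopropyl]-6-[(1E)-prop-1-en-1-yl]-2,3-dihydro-4H-pyran-4-ylidene}acetate | COC(=O)/C=C1/C=C(/C=C/C)OC[C@H]1[C@H](O[Si](C)(C)C(C)(C)C)C(C)=O | intermediate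
20 | (2E)-2-{(3S)-3-[(1S,2RS)-1-[(tert-butyldimethylsilyl)oxy]-2-hydroxypropyl]-6-[(1E)-prop-1-en-1-yl]-2,3-dihydro-4H-pyran-4-ylidene}ethan-1-ol | OC/C=C1/C=C(/C=C/C)OC[C@H]1[C@H](O[Si](C)(C)C(C)(C)C)C(C)O | intermediate
21 | (2E)-2-{(3S)-3-[(1S)-1-[(tert-butyldimethylsilyl)oxy]-2-oxopropyl]-6-[(1E)-prop-1-en-1-yl]-2,3-dihydro-4H-pyran-4-ylidene}acetaldehyde | O=C/C=C1/C=C(/C=C/C)OC[C@H]1[C@H](O[Si](C)(C)C(C)(C)C)C(C)=O | intermediate
22 | (7R,8S,8aS)-8-[(tert-butyldimethylsilyl)oxy]-7-hydroxy-7-methyl-3-[(1E)-prop-1-en-1-yl]-1,7,8,8a-tetrahydro-6H-isochromen-6-one | C/C=C/C1=CC2=CC(=O)[C@](C)(O)[C@@H](O[Si](C)(C)C(C)(C)C)[C@@H]2CO1 | intermediate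
23 | (7R,8S,8aS)-7,8-dihydroxy-7-methyl-3-[(1E)-prop-1-en-1-yl]-1,7,8,8a-tetrahydro-6H-isochromen-6-one | C/C=C/C1=CC2=CC(=O)[C@](C)(O)[C@@H](O)[C@@H]2CO1 | intermediate
24 | orsellinic acid (2,4-dihydroxy-6-methylbenzoic acid) | Cc1cc(O)cc(O)c1C(=O)O | starting material
25 | tert-butyldimethylsilyl 2,4-bis[(tert-butyldimethylsilyl)oxy]-6-methylbenzoate | Cc1cc(O[Si](C)(C)C(C)(C)C)cc(O[Si](C)(C)C(C)(C)C)c1C(=O)O[Si](C)(C)C(C)(C)C | intermediate
26 | 2,4-bis[(tert-butyldimethylsilyl)oxy]-6-methylbenzoyl chloride | Cc1cc(O[Si](C)(C)C(C)(C)C)cc(O[Si](C)(C)C(C)(C)C)c1C(Cl)=O | intermediate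
27 | (7R,8S,8aS)-7-hydroxy-7-methyl-6-oxo-3-[(1E)-prop-1-en-1-yl]-1,7,8,8a-tetrahydro-6H-isochromen-8-yl 2,4-bis[(tert-butyldimethylsilyl)oxy]-6-methylbenzoate | C/C=C/C1=CC2=CC(=O)[C@](C)(O)[C@@H](OC(=O)c3c(C)cc(O[Si](C)(C)C(C)(C)C)cc3O[Si](C)(C)C(C)(C)C)[C@@H]2CO1 | intermediate
28 | (7R,8S,8aS)-7-hydroxy-7-methyl-6-oxo-3-[(1E)-prop-1-en-1-yl]-1,7,8,8a-tetrahydro-6H-isochromen-8-yl 2,4-dihydroxy-6-methylbenzoate | C/C=C/C1=CC2=CC(=O)[C@](C)(O)[C@@H](OC(=O)c3c(C)cc(O)cc3O)[C@@H]2CO1 | target

Total step count: 18. Longest linear sequence: 16 (steps 1–14, 17, 18); steps 15 and 16 form the side branch.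

Steps most likely to fail

Step 13. The ring closure may suffer from poor facial selectivity at C7, from slow carbene addition to the electron-rich dienal, or from diversion of the acyl-anion intermediate into protonation or vinylogous pathways. The fallback replaces carbene umpolung by reductive coupling and sets out from 21. SmI2 (THF, t-BuOH, −78 °C) should effect a ketyl–carbonyl pinacol cyclisation, the samarium-bridged transition state delivering the cis-6,7-diol F1 with the C7 hydroxyl anti to the neighbouring silyloxy group. MnO2 (CH2Cl2, rt) should then oxidise only the allylic C6 carbinol, returning to the route at 22.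

Step 10. After the C–H addition the C1 hydroxyl may lactonise onto the cis ester or close in the 5-exo mode, or the phosphine may isomerise the alkynoate. The fallback reverses the order of ring formation and sets out from 15, in which C1 is still a PMB ether. Pd(OAc)2 with tris(2,6-dimethoxyphenyl)phosphine adds 17 to give the acyclic dienynoate F2, which cannot cyclise. i-Bu2AlH then gives the diol F3 and Dess–Martin periodinane the keto ynenal F4. The carbene-catalysed benzoin of step 13 closes the carbocycle first to the alkynyl cyclohexenone F5, and DDQ frees the primary alcohol F6. AuCl(PPh3)/AgSbF6 (or a catalytic amine base) should then close the pyran ring by 6-endo-dig conjugate addition of the C1 hydroxyl to the ynenone, for which no lactone pathway exists, returning to the route at 22.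

Step 17. Acylation of the hindered C8 hydroxyl next to the quaternary C7 may be slow, and the amine base may eliminate the new benzoate across C8–C8a. The fallback installs the ester before the ring is closed and sets out from 21. HF·pyridine removes the silyl group to give the acyclic α-hydroxy ketone F7, whose only hydroxyl is acylated by 26 (Et3N, DMAP) to the keto aldehyde benzoate F8. The carbene-catalysed benzoin under the conditions of step 13 then closes the carbocycle with the ester in place, returning to the route at 27.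

Further compounds
F1 | step 13 | 8-[(tert-butyldimethylsilyl)oxy]-7-methyl-3-[(1E)-prop-1-en-1-yl]-1,7,8,8a-tetrahydro-6H-isochromene-6,7-diol (cis-6,7-diol; C7, C8 and C8a as in 22) | C/C=C/C1=CC2=CC(O)[C@](C)(O)[C@@H](O[Si](C)(C)C(C)(C)C)[C@@H]2CO1
F2 | step 10 | methyl (2E,6E)-3-[(2S,3S)-3-[(tert-butyldimethylsilyl)oxy]-1-[(4-methoxybenzyl)oxy]-4-oxopentan-2-yl]octa-2,6-dien-4-ynoate | COC(=O)/C=C(/C#C/C=C/C)[C@@H](COCc1ccc(OC)cc1)[C@H](O[Si](C)(C)C(C)(C)C)C(C)=O
F3 | step 10 | (2E,6E)-3-[(2S,3S)-3-[(tert-butyldimethylsilyl)oxy]-4-hydroxy-1-[(4-methoxybenzyl)oxy]pentan-2-yl]octa-2,6-dien-4-yn-1-ol (carbinol epimers) | OC/C=C(/C#C/C=C/C)[C@@H](COCc1ccc(OC)cc1)[C@H](O[Si](C)(C)C(C)(C)C)C(C)O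
F4 | step 10 | (2E,6E)-3-[(2S,3S)-3-[(tert-butyldimethylsilyl)oxy]-1-[(4-methoxybenzyl)oxy]-4-oxopentan-2-yl]octa-2,6-dien-4-ynal | O=C/C=C(/C#C/C=C/C)[C@@H](COCc1ccc(OC)cc1)[C@H](O[Si](C)(C)C(C)(C)C)C(C)=O
F5 | step 10 | (4S,5S,6R)-5-[(tert-butyldimethylsilyl)oxy]-6-hydroxy-4-{[(4-methoxybenzyl)oxy]methyl}-6-methyl-3-[(3E)-pent-3-en-1-yn-1-yl]cyclohex-2-en-1-one | C/C=C/C#CC1=CC(=O)[C@](C)(O)[C@@H](O[Si](C)(C)C(C)(C)C)[C@@H]1COCc1ccc(OC)cc1
F6 | step 10 | (4S,5S,6R)-5-[(tert-butyldimethylsilyl)oxy]-6-hydroxy-4-(hydroxymethyl)-6-methyl-3-[(3E)-pent-3-en-1-yn-1-yl]cyclohex-2-en-1-one | C/C=C/C#CC1=CC(=O)[C@](C)(O)[C@@H](O[Si](C)(C)C(C)(C)C)[C@@H]1CO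
F7 | step 17 | (2E)-2-{(3S)-3-[(1S)-1-hydroxy-2-oxopropyl]-6-[(1E)-prop-1-en-1-yl]-2,3-dihydro-4H-pyran-4-ylidene}acetaldehyde | O=C/C=C1/C=C(/C=C/C)OC[C@H]1[C@H](O)C(C)=O
F8 | step 17 | (1S)-1-{(3S,4E)-4-(2-oxoethylidene)-6-[(1E)-prop-1-en-1-yl]-3,4-dihydro-2H-pyran-3-yl}-2-oxopropyl 2,4-bis[(tert-butyldimethylsilyl)oxy]-6-methylbenzoate | O=C/C=C1/C=C(/C=C/C)OC[C@H]1[C@H](OC(=O)c2c(C)cc(O[Si](C)(C)C(C)(C)C)cc2O[Si](C)(C)C(C)(C)C)C(C)=O
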